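**Retrosynthetic overview**
1. The route rests on one feature of the ten-membered carbocycle C1–C10: carbinol carbon C8 lies between butenolide carbon C7 and C9, and C9 is allylic to C10 once methyl C14 is carried as a methylene. C8(OH)–C9–C10(=C14H2) is the retron of a [2,3]-Wittig shift of a C8–O–C14 ether, so the carbocycle comes from contraction of an eleven-membered furylmethyl 2-substituted-allyl ether.
2. The butenolide (O, C6, C7, C11, C12) is carried as a 2-silylfuran and unveiled after the key step by singlet oxygen and dehydration (C5=C6). The C1 hemiketal is carried as its methyl ketal inside the 1,4-epoxide (oxolane) bridge.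
3. The eleven-membered ether is closed by Williamson etherification (O–C14). Its open precursor comes from a γ-lactone plus a 2-lithioallyl ether (C1–C10) and from a furyllithium plus an aldehyde, then deoxygenation (C5–C6).
4. Ring order: oxolanone (C1–C4, O) from (R)-linalool → oxolane ketal → eleven-membered ether → ten-membered carbocycle (key step) → butenolide from the furan.
5. Stereocentres: C4 from linalool, C1 fixed by the bridge, C8 in the key step, C10 by hydrogenation from the face remote from the C8 ester, side-chain carbon from the chloro acid.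

Key step: step 17

Remark: atoms carry the germacrane numbers of the target (C1 hemiketal carbon, C4 ether carbon with methyl C15, C5=C6, C7=C11, C8 acyloxy carbon, C10 with methyl C14, C12 lactone carbonyl, C13 acetoxymethyl carbon). TBS = tert-butyldimethylsilyl, TIPS = triisopropylsilyl, TES = triethylsilyl, TMS = trimethylsilyl. (R)-Linalool of high enantiomeric purity, 2-bromoprop-2-en-1-ol and the (R)-chloro acid 28 are assumed to be purchasable.

**Route**

Step 1
Reactants: 1 (R)-linalool
Product: 2 (5R)-5-ethenyl-5-methyloxolan-2-ol (lactol; both anomers)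
Conditions: O3 (1 equiv, Sudan Red 7B as end-point dye), pyridine (3 equiv), CH2Cl2, −78 °C
Reagents that add atoms: ozone, [O-][O+]=O
Why: Pyridine-moderated ozonolysis cleaves the electron-rich trisubstituted alkene well before the vinyl group and gives the aldehyde without a reductive work-up; the aldehyde closes onto the tertiary hydroxyl as the lactol, and the C4 stereocentre from linalool is untouched.

Step 2
Reactants: 2 (5R)-5-ethenyl-5-methyloxolan-2-ol
Product: 3 (5R)-5-ethenyl-5-methyloxolan-2-one
Conditions: TEMPO (cat.), PhI(OAc)2, CH2Cl2, rt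
Reagents that add atoms: none
Why: Oxoammonium oxidation of a lactol to the γ-lactone, chosen over chromium reagents so that the tertiary allylic oxygen cannot undergo oxidative transposition.

Step 3
Reactants: 3 (5R)-5-ethenyl-5-methyloxolan-2-one
Product: 4 (2R)-2-methyl-5-oxooxolane-2-carbaldehyde
Conditions: O3, pyridine (3 equiv), CH2Cl2, −78 °C
Reagents that add atoms: ozone, [O-][O+]=O
Why: Ozonolysis of the vinyl group gives the C5 aldehyde on a quaternary carbon, which cannot enolise or epimerise.

Step 4
Reactants: 5 furan-3,4-diyldimethanol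
Product: 6 [4-(TBS-oxymethyl)furan-3-yl]methanol
Conditions: NaH (1.0 equiv), THF, 0 °C → rt; TBSCl (1.0 equiv)
Reagents that add atoms: tert-butyldimethylsilyl chloride, CC(C)(C)[Si](C)(C)Cl
Why: Monosilylation of a symmetrical diol through its sparingly soluble monosodium alkoxide; the silylated arm becomes C8 and the free arm C13.

Step 5
Reactants: 6 [4-(TBS-oxymethyl)furan-3-yl]methanol
Product: 9 [4-(TBS-oxymethyl)-2-(trimethylsilyl)furan-3-yl]methanol, via dilithio derivative 7 (not isolated), via bis(trimethylsilyl) derivative 8 (not isolated)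
Conditions: n-BuLi (2.2 equiv), THF, −78 → 0 °C; TMSCl (2.5 equiv), −78 °C → rt; aq. citric acid, THF
Reagents that add atoms: chlorotrimethylsilane, C[Si](C)(C)Cl
Why: Alkoxide-directed lithiation of a 3-furylmethanol at the adjacent α-position, C- and O-silylation, and hydrolysis of the O–Si bond on work-up place silicon on the future C12, next to the carbon that bears C13.

Step 6
Reactants: 9 [4-(TBS-oxymethyl)-2-(trimethylsilyl)furan-3-yl]methanol
Product: 10 2-(trimethylsilyl)-3-(TIPS-oxymethyl)-4-(TBS-oxymethyl)furan
Conditions: TIPSCl, imidazole, DMF, rt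
Reagents that add atoms: chlorotri(propan-2-yl)silane, CC(C)[Si](Cl)(C(C)C)C(C)C
Why: Standard silylation; the bulky TIPS ether outlasts the TBS ether in step 14 and resists migration to a neighbouring alkoxide.

Step 7
Reactants: 10 2-(trimethylsilyl)-3-(TIPS-oxymethyl)-4-(TBS-oxymethyl)furan; 4 (2R)-2-methyl-5-oxooxolane-2-carbaldehyde
Product: 12 (5R)-5-{hydroxy[3-(TBS-oxymethyl)-4-(TIPS-oxymethyl)-5-(trimethylsilyl)furan-2-yl]methyl}-5-methyloxolan-2-one (both carbinol epimers), via 5-lithiofuran 11 (not isolated)
Conditions: sec-BuLi (1.1 equiv), THF, −78 °C; then 4, −78 °C; AcOH, −78 °C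
Reagents that add atoms: none
Why: α-Lithiation of the only free furan position and 1,2-addition to the aldehyde, which is far more electrophilic than the lactone at −78 °C, form C5–C6; the carbinol centre is removed later, and the cold acid quench forestalls translactonisation and 1,4 O→C silyl migration.

Step 8
Reactants: 12 furyl carbinol lactone
Product: 13 O-phenyl thionocarbonate of 12
Conditions: PhOC(S)Cl, pyridine, DMAP (cat.), CH2Cl2, 0 °C → rt
Reagents that add atoms: O-phenyl chlorothionoformate, S=C(Cl)Oc1ccccc1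
Why: Thioacylation of the secondary alcohol under neutral conditions that spare the lactone (first half of the Barton–McCombie deoxygenation).

Step 9
Reactants: 13 O-phenyl thionocarbonate
Product: 14 (5R)-5-methyl-5-{[3-(TBS-oxymethyl)-4-(TIPS-oxymethyl)-5-(trimethylsilyl)furan-2-yl]methyl}oxolan-2-one
Conditions: Bu3SnH, AIBN (cat.), toluene, 90 °C
Reagents that add atoms: none
Why: Barton–McCombie radical deoxygenation through a stabilised 2-furylmethyl radical gives the C5 methylene; lactone, silyl ethers and the C–Si bond are inert to tin hydride.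

Step 10
Reactants: 15 2-bromoprop-2-en-1-ol
Product: 16 [(2-bromoprop-2-en-1-yl)oxy]triethylsilane
Conditions: TESCl, imidazole, CH2Cl2, 0 °C
Reagents that add atoms: chlorotriethylsilane, CC[Si](Cl)(CC)CC
Why: Silylation; TES is the most labile of the three silyl ethers and is shed in step 12.

Step 11
Reactants: 16 [(2-bromoprop-2-en-1-yl)oxy]triethylsilane; 14 deoxygenated lactone
Product: 18 cyclic hemiketal of the γ-hydroxy enone (2-hydroxyoxolane carrying the 3-(TES-oxy)prop-1-en-2-yl group at C1; both C1 epimers), via 2-lithioallyl triethylsilyl ether 17 (not isolated)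
Conditions: 16, tert-BuLi (2 equiv), Et2O, −78 °C; then 14 in THF, −78 °C; aq. NH4Cl
Reagents that add atoms: none
Why: Bromine–lithium exchange and mono-addition of the vinyllithium to the γ-lactone, whose lithium lactolate is stable at −78 °C, form C1–C10 and bring in C9 and C14.

Step 12
Reactants: 18 hemiketal
Product: 19 2-[(2S,5R)-2-methoxy-5-methyl-5-{[3-(TBS-oxymethyl)-4-(TIPS-oxymethyl)-5-(trimethylsilyl)furan-2-yl]methyl}oxolan-2-yl]prop-2-en-1-ol
Conditions: PPTS (cat.), MeOH, 0 °C → rt
Reagents that add atoms: methanol, CO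
Why: Acid-catalysed exchange of the hemiketal hydroxyl for methoxyl through the oxolanyl oxocarbenium ion, with methanolysis of the TES ether in the same flask; the C1 epimers equilibrate, the (1S) epimer with C5 and C10 cis on the oxolane is separated and taken on, and its epimer is returned to the same conditions.

Step 13
Reactants: 19 allylic alcohol
Product: 21 allylic chloride (C14–Cl), via allylic mesylate 20 (not isolated)
Conditions: MsCl, Et3N, CH2Cl2, −20 °C; then LiCl, THF, rt
Reagents that add atoms: lithium chloride, [Li+].[Cl-]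
Why: Mesylation and displacement by chloride; SN2 and SN2′ attack give the same product because both allyl termini are CH2 groups.

Step 14
Reactants: 21 allylic chloride
Product: 22 chloro alcohol with free C8 hydroxyl
Conditions: HF·pyridine, pyridine, THF, 0 °C
Reagents that add atoms: none
Why: Buffered HF·pyridine cleaves the primary TBS ether faster than the TIPS ether and leaves the ketal, the allylic chloride and the furan C–Si bond intact.

Step 15
Reactants: 22 chloro alcohol
Product: 23 eleven-membered furan-fused ether (ring C1–C2–C3–C4–C5–C6=C7–C8–O–C14–C10; 1,4-epoxide bridge; 1S,4R; 1-OMe; exocyclic C10=C9H2; C13 OTIPS; C12 SiMe3)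
Conditions: NaH, Bu4NI (cat.), THF, 40 °C, slow addition of 22 (final 2 mM)
Reagents that add atoms: none
Why: Intramolecular Williamson etherification under high dilution closes the eleven-membered ring through a C–O bond; the cis-2,5-disubstituted oxolane holds both arms on one face, and SN2 and SN2′ attack converge on one product.

Step 16
Reactants: 23 eleven-membered ether, C13 OTIPS
Product: 24 eleven-membered ether with free C13 hydroxyl
Conditions: Bu4NF, AcOH (1:1), THF, rt
Reagents that add atoms: none
Why: Fluoride cleavage of the TIPS ether, buffered so that no free alkoxide arises next to the C12 silyl group and no Brook-type loss of silicon occurs.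

Step 17
Reactants: 24 eleven-membered ether with free C13 hydroxyl
Product: 26 ten-membered furan-fused diol (8S; C8 OH; exocyclic C10=C14H2; C13 OH), via O13,C8-dilithio derivative 25 (not isolated)
Conditions: n-BuLi (1.05 equiv), THF, −78 °C; then sec-BuLi (2.2 equiv), TMEDA, −78 → −40 °C; aq. NH4Cl
Reagents that add atoms: none
Why: Proposed new method: the C13 lithium alkoxide formed by the first equivalent of base brings sec-BuLi to the neighbouring C8–H (furylmethyl and α to the ring oxygen), and the resulting carbanion attacks the exocyclic C9 terminus of the 2-substituted allyl unit through a five-centre envelope transition state while O–C14 breaks, a [2,3]-Wittig shift; the closest known reactions are the acyclic [2,3]-Wittig rearrangement of arylmethyl 2-substituted-allyl ethers and the [2,3]-Wittig ring contraction of macrocyclic diallyl and allyl propargyl ethers, where the alkene lies in the ring and three atoms are extruded, whereas here the alkene is exocyclic and the ring loses O and C14 and gains C9. The ten-membered carbocycle C1–C10 is closed by the C8–C9 bond as a contraction of the eleven-membered ether, with the ring atoms outside the five-centre array staying in place. Because both allyl termini are CH2 groups, a competing [1,2] shift would give the same constitution. C8 is the only new stereocentre: lithium should sit on the face of the oxolane oxygen, chelated by it and by the ring ether oxygen, and C9 should bond anti to lithium (the shift inverts the metal-bearing carbon), which leaves the oxygen on that face, 8S. The selectivity needed is metalation at C8 and not at C14, C5 or C12: the alkoxide direction secures the first two, the silyl group blocks C12, and no silyl ether remains that could be deprotonated and undergo a retro-Brook shift.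

Step 18
Reactants: 26 ten-membered diol
Product: 27 C13 acetate with free C8 hydroxyl
Conditions: Ac2O (1.1 equiv), pyridine, CH2Cl2, −20 °C
Reagents that add atoms: acetic anhydride, CC(=O)OC(C)=O
Why: Acylation of the primary furylmethyl alcohol in preference to the hindered secondary ring carbinol at low temperature.

Step 19
Reactants: 28 (R)-3-chloro-2-hydroxy-2-methylpropanoic acid
Product: 30 (R)-3-chloro-2-methyl-2-(triethylsilyloxy)propanoic acid, via bis(triethylsilyl) derivative 29 (not isolated)
Conditions: TESOTf (2.3 equiv), 2,6-lutidine, CH2Cl2, 0 °C; then H2O, THF, rt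
Reagents that add atoms: triethylsilyl trifluoromethanesulfonate, CC[Si](CC)(CC)OS(=O)(=O)C(F)(F)F
Why: Silylation of both hydroxyl functions and hydrolysis of the labile silyl ester leave the tertiary stereocentre untouched and mask the chlorohydrin so that later bases cannot close it to an epoxide.

Step 20
Reactants: 27 C13 acetate with free C8 hydroxyl; 30 silyl-protected acid
Product: 32 C8 ester (8S) of the furan-fused ten-membered ring, via mixed anhydride 31 (not isolated)
Conditions: 30, 2,4,6-trichlorobenzoyl chloride, Et3N, THF, rt; then 27, DMAP, toluene, rt → 40 °C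
Reagents that add atoms: none
Why: Yamaguchi esterification through the mixed anhydride and the acylpyridinium ion acylates the hindered C8 hydroxyl with retention, before hydrogenation so that this hydroxyl cannot steer hydrogen to its own face.

Step 21
Reactants: 32 C8 ester with C10 methylene
Product: 33 C8 ester with 10R methyl group
Conditions: RhCl(PPh3)3 (10 mol%), H2 (4 atm), benzene, rt
Reagents that add atoms: none
Why: Homogeneous hydrogenation of the 1,1-disubstituted alkene with a catalyst that leaves the furan, C–O and C–Cl bonds alone and is not steered by oxygen functions; hydrogen should add to the face remote from the C8 acyloxy group (1,3 to C10, on the face of the oxolane oxygen), which sets 10R with the methyl cis to the C8 oxygen.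

Step 22
Reactants: 33 silylfuran ester
Product: 36 γ-hydroxybutenolide (C12 lactone carbonyl; C6 hemiketal, both epimers), via furan endoperoxide 34 (not isolated), via trimethylsilyl ester 35 (not isolated)
Conditions: O2, visible light, tetraphenylporphyrin (cat.), CH2Cl2, −78 °C; then H2O, warm to rt
Reagents that add atoms: dioxygen (as singlet oxygen), O=O
Why: [4+2] Cycloaddition of singlet oxygen across C6 and C12, shift of silicon from C12 to peroxide oxygen with O–O cleavage, and hydrolysis make the carbon that carried silicon the lactone carbonyl (regiospecific silylfuran photooxygenation); no other alkene is left for an ene reaction.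

Step 23
Reactants: 36 γ-hydroxybutenolide
Product: 38 (5E)-ylidene butenolide with 1-OMe and side-chain OTES, via pseudo-mesylate 37 (not isolated)
Conditions: MsCl, Et3N, CH2Cl2, −20 → 0 °C
Reagents that add atoms: none
Why: Sulfonylation of the pseudo-acid hydroxyl and loss of methanesulfonic acid toward C5, the only neighbour of C6 that bears hydrogen, give the C5=C6 bond; the ten-membered ring allows only the geometry with C4 and C7 cis.

Step 24
Reactants: 38 protected ylidene butenolide
Product: 39 target, CNP0414417.3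
Conditions: aq. HF (48%), MeCN, 0 °C → rt
Reagents that add atoms: water, O
Why: Aqueous acid hydrolyses the bridged methyl ketal to the hemiketal, whose C1 configuration is fixed by the oxygen bridge, and removes the tertiary TES ether; acetate, enol lactone and chlorohydrin ester tolerate these conditions.

**Compound list**
1 | (R)-linalool, (3R)-3,7-dimethylocta-1,6-dien-3-ol | C=C[C@@](O)(C)CCC=C(C)C | starting material
2 | (5R)-5-ethenyl-5-methyloxolan-2-ol, both anomers | C=C[C@@]1(C)CCC(O)O1 | intermediate
3 | (5R)-5-ethenyl-5-methyloxolan-2-one | C=C[C@@]1(C)CCC(=O)O1 | intermediate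
4 | (2R)-2-methyl-5-oxooxolane-2-carbaldehyde | O=C[C@@]1(C)CCC(=O)O1 | intermediate
5 | furan-3,4-diyldimethanol | OCc1cocc1CO | starting material
6 | [4-(TBS-oxymethyl)furan-3-yl]methanol | OCc1cocc1CO[Si](C)(C)C(C)(C)C | intermediate
7 | dilithio derivative of 6 (lithium alkoxide, lithium on the adjacent ring α-carbon) | [Li]OCc1c([Li])occ1CO[Si](C)(C)C(C)(C)C | intermediate
8 | C,O-bis(trimethylsilyl) derivative of 6 | C[Si](C)(C)OCc1c([Si](C)(C)C)occ1CO[Si](C)(C)C(C)(C)C | intermediate
9 | [4-(TBS-oxymethyl)-2-(trimethylsilyl)furan-3-yl]methanol | OCc1c([Si](C)(C)C)occ1CO[Si](C)(C)C(C)(C)C | intermediate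
10 | 2-(trimethylsilyl)-3-(TIPS-oxymethyl)-4-(TBS-oxymethyl)furan | CC(C)[Si](C(C)C)(C(C)C)OCc1c([Si](C)(C)C)occ1CO[Si](C)(C)C(C)(C)C | intermediate
11 | 5-lithio derivative of 10 | CC(C)[Si](C(C)C)(C(C)C)OCc1c([Si](C)(C)C)oc([Li])c1CO[Si](C)(C)C(C)(C)C | intermediate
12 | (5R)-5-{hydroxy[3-(TBS-oxymethyl)-4-(TIPS-oxymethyl)-5-(trimethylsilyl)furan-2-yl]methyl}-5-methyloxolan-2-one, both carbinol epimers | CC(C)[Si](C(C)C)(C(C)C)OCc1c([Si](C)(C)C)oc(C(O)[C@@]2(C)CCC(=O)O2)c1CO[Si](C)(C)C(C)(C)C | intermediate
13 | O-phenyl thionocarbonate of 12 | CC(C)[Si](C(C)C)(C(C)C)OCc1c([Si](C)(C)C)oc(C(OC(=S)Oc3ccccc3)[C@@]2(C)CCC(=O)O2)c1CO[Si](C)(C)C(C)(C)C | intermediate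
14 | (5R)-5-methyl-5-{[3-(TBS-oxymethyl)-4-(TIPS-oxymethyl)-5-(trimethylsilyl)furan-2-yl]methyl}oxolan-2-one | CC(C)[Si](C(C)C)(C(C)C)OCc1c([Si](C)(C)C)oc(C[C@@]2(C)CCC(=O)O2)c1CO[Si](C)(C)C(C)(C)C | intermediate
15 | 2-bromoprop-2-en-1-ol | OCC(Br)=C | starting material
16 | [(2-bromoprop-2-en-1-yl)oxy]triethylsilane | CC[Si](CC)(CC)OCC(Br)=C | intermediate
17 | triethyl[(2-lithioprop-2-en-1-yl)oxy]silane | CC[Si](CC)(CC)OCC([Li])=C | intermediate
18 | hemiketal: (5R)-2-hydroxy-2-[3-(TES-oxy)prop-1-en-2-yl]-5-methyl-5-(furylmethyl)oxolane, furyl as in 14, both C1 epimers | CC(C)[Si](C(C)C)(C(C)C)OCc1c([Si](C)(C)C)oc(C[C@@]2(C)CCC(O)(O2)C(=C)CO[Si](CC)(CC)CC)c1CO[Si](C)(C)C(C)(C)C | intermediate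
19 | 2-[(2S,5R)-2-methoxy-5-methyl-5-(furylmethyl)oxolan-2-yl]prop-2-en-1-ol, furyl as in 14 | CC(C)[Si](C(C)C)(C(C)C)OCc1c([Si](C)(C)C)oc(C[C@@]2(C)CC[C@](OC)(O2)C(=C)CO)c1CO[Si](C)(C)C(C)(C)C | intermediate
20 | methanesulfonate of 19 | CC(C)[Si](C(C)C)(C(C)C)OCc1c([Si](C)(C)C)oc(C[C@@]2(C)CC[C@](OC)(O2)C(=C)COS(C)(=O)=O)c1CO[Si](C)(C)C(C)(C)C | intermediate
21 | allylic chloride from 19 (C14–Cl) | CC(C)[Si](C(C)C)(C(C)C)OCc1c([Si](C)(C)C)oc(C[C@@]2(C)CC[C@](OC)(O2)C(=C)CCl)c1CO[Si](C)(C)C(C)(C)C | intermediate
22 | chloro alcohol: 21 with free C8 hydroxyl | CC(C)[Si](C(C)C)(C(C)C)OCc1c([Si](C)(C)C)oc(C[C@@]2(C)CC[C@](OC)(O2)C(=C)CCl)c1CO | intermediate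
23 | eleven-membered furan-fused ether, (1S,4R)-1,4-epoxy-1-methoxy, C8–O–C14, exocyclic C10=C9H2, C13 OTIPS, C12 SiMe3 | CC(C)[Si](C(C)C)(C(C)C)OCc1c2c(C[C@@]3(C)CC[C@](OC)(O3)C(=C)COC2)oc1[Si](C)(C)C | intermediate
24 | eleven-membered ether 23 with free C13 hydroxyl | OCc1c2c(C[C@@]3(C)CC[C@](OC)(O3)C(=C)COC2)oc1[Si](C)(C)C | intermediate
25 | O13,C8-dilithio derivative of 24 | [Li]OCc1c2c(C[C@@]3(C)CC[C@](OC)(O3)C(=C)COC2[Li])oc1[Si](C)(C)C | intermediate
26 | ten-membered furan-fused diol, (1S,4R,8S), 8-OH, exocyclic C10=C14H2, C13 OH | OCc1c2c(C[C@@]3(C)CC[C@](OC)(O3)C(=C)C[C@@H]2O)oc1[Si](C)(C)C | intermediate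
27 | C13 acetate of 26 | CC(=O)OCc1c2c(C[C@@]3(C)CC[C@](OC)(O3)C(=C)C[C@@H]2O)oc1[Si](C)(C)C | intermediate
28 | (R)-3-chloro-2-hydroxy-2-methylpropanoic acid | OC(=O)[C@@](C)(O)CCl | starting material
29 | triethylsilyl (R)-3-chloro-2-methyl-2-(triethylsilyloxy)propanoate | CC[Si](CC)(CC)OC(=O)[C@@](C)(O[Si](CC)(CC)CC)CCl | intermediate
30 | (R)-3-chloro-2-methyl-2-(triethylsilyloxy)propanoic acid | OC(=O)[C@@](C)(O[Si](CC)(CC)CC)CCl | intermediate
31 | mixed anhydride of 30 with 2,4,6-trichlorobenzoic acid | O=C(OC(=O)[C@@](C)(O[Si](CC)(CC)CC)CCl)c1c(Cl)cc(Cl)cc1Cl | intermediate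
32 | C8 ester of 27 with acid 30 (8S), C10 methylene | CC(=O)OCc1c2c(C[C@@]3(C)CC[C@](OC)(O3)C(=C)C[C@@H]2OC(=O)[C@@](C)(O[Si](CC)(CC)CC)CCl)oc1[Si](C)(C)C | intermediate
33 | hydrogenated ester, (1S,4R,8S,10R) | CC(=O)OCc1c2c(C[C@@]3(C)CC[C@](OC)(O3)[C@H](C)C[C@@H]2OC(=O)[C@@](C)(O[Si](CC)(CC)CC)CCl)oc1[Si](C)(C)C | intermediate
34 | furan endoperoxide of 33 (O–O across C6 and C12) | CC(=O)OCC1=C2C3(C[C@@]4(C)CC[C@](OC)(O4)[C@H](C)C[C@@H]2OC(=O)[C@@](C)(O[Si](CC)(CC)CC)CCl)OOC1([Si](C)(C)C)O3 | intermediate
35 | trimethylsilyl (Z)-keto enoate (C6 ketone, C12 silyl ester) | CC(=O)OC/C(C(=O)O[Si](C)(C)C)=C1/C(=O)C[C@@]2(C)CC[C@](OC)(O2)[C@H](C)C[C@@H]1OC(=O)[C@@](C)(O[Si](CC)(CC)CC)CCl | intermediate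
36 | γ-hydroxybutenolide (6-OH, both C6 epimers) | CC(=O)OCC1=C2C(O)(C[C@@]3(C)CC[C@](OC)(O3)[C@H](C)C[C@@H]2OC(=O)[C@@](C)(O[Si](CC)(CC)CC)CCl)OC1=O | intermediate
37 | pseudo-mesylate of 36 | CC(=O)OCC1=C2C(OS(C)(=O)=O)(C[C@@]3(C)CC[C@](OC)(O3)[C@H](C)C[C@@H]2OC(=O)[C@@](C)(O[Si](CC)(CC)CC)CCl)OC1=O | intermediate
38 | (5E)-ylidene butenolide, 1-OMe, side-chain OTES | CC(=O)OCC1=C2/C(=C\[C@@]3(C)CC[C@](OC)(O3)[C@H](C)C[C@@H]2OC(=O)[C@@](C)(O[Si](CC)(CC)CC)CCl)OC1=O | intermediate
39 | CNP0414417.3 | CC(=O)OCC1=C2/C(=C\[C@@]3(C)CC[C@](O)(O3)[C@H](C)C[C@@H]2OC(=O)[C@@](C)(O)CCl)OC1=O | target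

**Totals**
Total steps: 24. Longest linear sequence: 19 steps (steps 4–9, 11–18 and 20–24, from furan-3,4-diyldimethanol 5).

**Steps most likely to fail**

1. Step 17 (the labelled step). What may go wrong: metalation at C14 or C5 instead of C8, a sluggish shift inside the bridged ring, or C9 meeting the wrong face of C8. Fallback, by known chemistry: it sets out from chloro alcohol 22, so it also passes by steps 15 and 16, and returns at diol 26. MnO2 oxidises the furylmethyl alcohol to the furan-3-carbaldehyde F1. CrCl2 with LiI in THF–DMF under high dilution closes C8–C9 directly by intramolecular Nozaki–Hiyama allylation, again with a single constitution because both allyl termini are CH2 groups, and gives the ten-membered carbinol as C8 epimers F2. Dess–Martin periodinane gives the furyl ketone F3. (R)-2-Methyl-CBS-oxazaborolidine with catecholborane reduces it under reagent control, with the furan as the large group, to the 8S carbinol F4. Bu4NF buffered with acetic acid removes the TIPS group to give 26.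

2. Step 15. What may go wrong: oligomerisation in place of closure of the medium ring, slow displacement at the hindered allylic chloride, or silyl transfer from O13 to the C8 alkoxide. Fallback: it sets out from allylic alcohol 19 and returns at macrocycle 23. Methyl chloroformate and pyridine give the allylic methyl carbonate F5, and HF·pyridine frees the C8 hydroxyl to give hydroxy carbonate F6. Pd2(dba)3 with dppb (zerovalent palladium) in dilute THF ionises the carbonate to a π-allyl complex with two equivalent termini. The methoxide released deprotonates the C8 hydroxyl, which closes the ether by intramolecular Tsuji–Trost O-allylation under neutral conditions, with no free alkoxide standing beside the silyl ether.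

3. Step 21. What may go wrong: hydrogen delivered to the wrong face of the hindered methylene group, or no turnover. Fallback: it sets out from hydroxy acetate 27 and returns at ester 33. Dess–Martin periodinane gives furyl ketone F7. (S)-2-Methyl-CBS-oxazaborolidine with catecholborane gives the 8R carbinol F8, whose hydroxyl lies on the face away from the oxolane oxygen. [Ir(cod)(PCy3)(py)]PF6 and H2 in CH2Cl2 then deliver hydrogen from that hydroxyl to C10 and give the 8R,10R alcohol F9. Mitsunobu esterification of F9 with acid 30 (PPh3, DIAD) inverts C8 and gives 33.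

Further compounds
F1 | step 17 | furan-3-carbaldehyde from 22 (C8 aldehyde, C14 chloride, C13 OTIPS) | CC(C)[Si](C(C)C)(C(C)C)OCc1c([Si](C)(C)C)oc(C[C@@]2(C)CC[C@](OC)(O2)C(=C)CCl)c1C=O
F2 | step 17 | ten-membered C8 carbinol, C13 OTIPS, both C8 epimers | CC(C)[Si](C(C)C)(C(C)C)OCc1c2c(C[C@@]3(C)CC[C@](OC)(O3)C(=C)CC2O)oc1[Si](C)(C)C
F3 | step 17 | ten-membered C8 furyl ketone, C13 OTIPS | CC(C)[Si](C(C)C)(C(C)C)OCc1c2c(C[C@@]3(C)CC[C@](OC)(O3)C(=C)CC2=O)oc1[Si](C)(C)C
F4 | step 17 | (8S) ten-membered carbinol, C13 OTIPS | CC(C)[Si](C(C)C)(C(C)C)OCc1c2c(C[C@@]3(C)CC[C@](OC)(O3)C(=C)C[C@@H]2O)oc1[Si](C)(C)C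
F5 | step 15 | allylic methyl carbonate of 19 | CC(C)[Si](C(C)C)(C(C)C)OCc1c([Si](C)(C)C)oc(C[C@@]2(C)CC[C@](OC)(O2)C(=C)COC(=O)OC)c1CO[Si](C)(C)C(C)(C)C
F6 | step 15 | hydroxy carbonate (free C8 hydroxyl) | CC(C)[Si](C(C)C)(C(C)C)OCc1c([Si](C)(C)C)oc(C[C@@]2(C)CC[C@](OC)(O2)C(=C)COC(=O)OC)c1CO
F7 | step 21 | C8 furyl ketone, C13 acetate | CC(=O)OCc1c2c(C[C@@]3(C)CC[C@](OC)(O3)C(=C)CC2=O)oc1[Si](C)(C)C
F8 | step 21 | (8R) carbinol, C13 acetate, C10 methylene | CC(=O)OCc1c2c(C[C@@]3(C)CC[C@](OC)(O3)C(=C)C[C@H]2O)oc1[Si](C)(C)C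
F9 | step 21 | (8R,10R) carbinol, C13 acetate | CC(=O)OCc1c2c(C[C@@]3(C)CC[C@](OC)(O3)[C@H](C)C[C@H]2O)oc1[Si](C)(C)C
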